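**Plan**

- Cuts, in retrosynthetic order: the nine O–benzyl bonds; the C2–C7' bond between the two dihydrobenzofurans; the C2'–aryl bond to ring D; in each half the furan O1–C2 bond (traced back to a 3-bromochroman-2-one) and the C3–aryl bond (traced back to a coumarin).
- Forward: two coumarins are made (pyranone ring by Wittig olefination/lactonization). Each takes up the same 3,5-bis(benzyloxy)phenyl group at C4. Each six-membered lactone is contracted to the dihydrofuran ring with CO2H on C2. The lower acid is arylated with ring D, the two halves are joined, and the benzyl groups are removed.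
- Enabling feature: C2 (and C2') is an sp3 carbon bonded to the furan oxygen O1 and flanked by the C3 stereocenter that carries the 3,5-dioxygenated aryl ring. A carboxyl group on it leaves as CO2 to give an O1-stabilized, planar radical with no memory of its configuration, which nickel arylates anti to the C3 aryl group.
- Stereochemistry: C3 and C3' come from the rhodium/(R)-SEGPHOS 1,4-additions. C2 and C2' are set by substrate control in the two stereoconvergent decarboxylative arylations (C2 epimer mixtures funnel to trans). The E alkene comes from the Heck reaction.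
- Labels: unprimed positions = styryl-bearing (upper) dihydrobenzofuran; primed = lower dihydrobenzofuran; ring D = the 2,4-dioxygenated phenyl ring on C2'.

Key step: step 14

Remark: all nine phenols are carried as benzyl ethers, which survive every step and are removed without hydrogenation; the five building blocks marked as starting materials in the compound list are taken as commercial.

**Route**

Step 1
Reactants: 1 4-bromo-2,6-dimethoxybenzaldehyde
Product: 2 4-bromo-2,6-dihydroxybenzaldehyde
Conditions: BBr3, CH2Cl2, −78 °C → rt; H2O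
Reagents that add atoms: none
Why: Lewis acid cleavage of aryl methyl ethers, in which BBr3 chelated between the aldehyde oxygen and each ortho methoxy group should remove both methyl groups as MeBr and leave the C–Br bond untouched.

Step 2
Reactants: 2 4-bromo-2,6-dihydroxybenzaldehyde
Product: 4 7-bromo-5-hydroxy-2H-chromen-2-one, via ethyl 3-(4-bromo-2,6-dihydroxyphenyl)prop-2-enoate 3 (not isolated)
Conditions: Ph3P=CHCO2Et, PhNEt2, reflux
Reagents that add atoms: ethyl (triphenylphosphoranylidene)acetate, CCOC(=O)C=P(c1ccccc1)(c1ccccc1)c1ccccc1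
Why: Wittig olefination followed in the same pot by thermal E/Z equilibration and lactonization of the Z ester (the classical salicylaldehyde-to-coumarin sequence) should close the pyranone ring through either of the two equivalent hydroxyl groups, so no regiochemical question arises.

Step 3
Reactants: 4 7-bromo-5-hydroxy-2H-chromen-2-one
Product: 5 5-(benzyloxy)-7-bromo-2H-chromen-2-one
Conditions: BnBr, K2CO3, DMF, rt
Reagents that add atoms: benzyl bromide, BrCc1ccccc1
Why: Williamson ether synthesis on the one remaining acidic phenol, the lactone being stable to K2CO3 at room temperature.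

Step 4
Reactants: 5 5-(benzyloxy)-7-bromo-2H-chromen-2-one; 6 1-(benzyloxy)-4-ethenylbenzene
Product: 7 5-(benzyloxy)-7-[(E)-2-[4-(benzyloxy)phenyl]ethenyl]-2H-chromen-2-one
Conditions: Pd(OAc)2 (5 mol%), P(o-tol)3, Et3N, DMF, 100 °C
Reagents that add atoms: none
Why: Mizoroki–Heck reaction, in which syn insertion of the styrene into the aryl–palladium bond and syn β-hydride elimination should give the E stilbene, the styrene being a far better acceptor than the coumarin C3=C4 bond.

Step 5
Reactants: 7 5-(benzyloxy)-7-[(E)-2-[4-(benzyloxy)phenyl]ethenyl]-2H-chromen-2-one; 8 [3,5-bis(benzyloxy)phenyl]boronic acid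
Product: 9 (4R)-5-(benzyloxy)-4-[3,5-bis(benzyloxy)phenyl]-7-[(E)-2-[4-(benzyloxy)phenyl]ethenyl]-3,4-dihydro-2H-chromen-2-one
Conditions: Rh(acac)(C2H4)2 (3 mol%), (R)-SEGPHOS, 8 in excess, dioxane/H2O 10:1, 60 °C
Reagents that add atoms: none
Why: Hayashi–Miyaura asymmetric 1,4-addition, in which the aryl–rhodium species formed by transmetalation adds to C4 of the coumarin on the face chosen by the (R)-SEGPHOS ligand, which by analogy with additions to simpler coumarins should give the 4R lactone, while the unactivated stilbene does not insert.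

Step 6
Reactants: 9 (4R)-5-(benzyloxy)-4-[3,5-bis(benzyloxy)phenyl]-7-[(E)-2-[4-(benzyloxy)phenyl]ethenyl]-3,4-dihydro-2H-chromen-2-one
Product: 12 (3R)-4-(benzyloxy)-3-[3,5-bis(benzyloxy)phenyl]-6-[(E)-2-[4-(benzyloxy)phenyl]ethenyl]-2,3-dihydro-1-benzofuran-2-carboxylic acid (C2 epimer mixture), via 3-bromochromanone 10 (not isolated), via ring-opened 2-bromo-3-(2-hydroxyaryl)propanoic acid 11 (not isolated)
Conditions: LiN(SiMe3)2, THF, −78 °C; BrCCl2CCl2Br, −78 °C; then LiOH, THF/H2O, 0 °C → rt; aq. HCl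
Reagents that add atoms: lithium hydroxide, [Li+].[OH-]
Why: Enolate bromination followed by the coumarin-to-coumaranic-acid ring contraction, in which hydroxide opens the aryl lactone and the liberated phenoxide displaces the α-bromide in a 5-exo-tet SN2 reaction, the C4 stereocenter (now C3) not being touched and the configuration at the new C2 being irrelevant because step 14 erases it.

Step 7
Reactants: 13 3-(benzyloxy)phenol
Product: 14 5-(benzyloxy)-2-bromophenol
Conditions: NBS, i-Pr2NH (10 mol%), CH2Cl2, 0 °C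
Reagents that add atoms: N-bromosuccinimide, O=C1CCC(=O)N1Br
Why: Amine-mediated ortho-selective electrophilic bromination of a phenol, in which the ortho position that is also para to the benzyloxy group is doubly activated and unhindered, so bromine should enter there and not between the two oxygens.

Step 8
Reactants: 14 5-(benzyloxy)-2-bromophenol
Product: 15 6-(benzyloxy)-3-bromo-2-hydroxybenzaldehyde
Conditions: MgCl2, Et3N, (CH2O)n, MeCN, reflux
Reagents that add atoms: paraformaldehyde (as formaldehyde), C=O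
Why: Casnati–Skattebøl magnesium-mediated ortho-formylation, in which the magnesium phenoxide delivers formaldehyde only to an ortho position and the single free one lies between the hydroxyl and the benzyloxy group.

Step 9
Reactants: 15 6-(benzyloxy)-3-bromo-2-hydroxybenzaldehyde
Product: 17 5-(benzyloxy)-8-bromo-2H-chromen-2-one, via ethyl 3-[6-(benzyloxy)-3-bromo-2-hydroxyphenyl]prop-2-enoate 16 (not isolated)
Conditions: Ph3P=CHCO2Et, PhNEt2, reflux
Reagents that add atoms: ethyl (triphenylphosphoranylidene)acetate, CCOC(=O)C=P(c1ccccc1)(c1ccccc1)c1ccccc1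
Why: Wittig olefination and thermal lactonization as in step 2, in which only the hydroxyl group next to bromine is free, so the 8-bromo-5-benzyloxy pattern is fixed by the substrate.

Step 10
Reactants: 17 5-(benzyloxy)-8-bromo-2H-chromen-2-one; 8 [3,5-bis(benzyloxy)phenyl]boronic acid
Product: 18 (4R)-5-(benzyloxy)-4-[3,5-bis(benzyloxy)phenyl]-8-bromo-3,4-dihydro-2H-chromen-2-one
Conditions: Rh(acac)(C2H4)2 (3 mol%), (R)-SEGPHOS, 8 in excess, dioxane/H2O 10:1, 60 °C
Reagents that add atoms: none
Why: Hayashi–Miyaura asymmetric 1,4-addition as in step 5, in which the same catalyst should set the 4R center and the aryl bromide should be inert to monovalent rhodium under these conditions.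

Step 11
Reactants: 18 (4R)-5-(benzyloxy)-4-[3,5-bis(benzyloxy)phenyl]-8-bromo-3,4-dihydro-2H-chromen-2-one
Product: 21 (3R)-4-(benzyloxy)-3-[3,5-bis(benzyloxy)phenyl]-7-bromo-2,3-dihydro-1-benzofuran-2-carboxylic acid (C2 epimer mixture), via 3,8-dibromochromanone 19 (not isolated), via ring-opened 2-bromo-3-(2-hydroxyaryl)propanoic acid 20 (not isolated)
Conditions: LiN(SiMe3)2, THF, −78 °C; BrCCl2CCl2Br, −78 °C; then LiOH, THF/H2O, 0 °C → rt; aq. HCl
Reagents that add atoms: lithium hydroxide, [Li+].[OH-]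
Why: Enolate bromination and hydroxide-induced lactone-to-dihydrofuran ring contraction as in step 6, in which the phenoxide ortho to bromine closes the five-membered ring by 5-exo-tet SN2 displacement without touching the C3 stereocenter or the aryl bromide.

Step 12
Reactants: 22 1,3-bis(benzyloxy)benzene
Product: 23 2,4-bis(benzyloxy)-1-iodobenzene
Conditions: NIS, TFA (cat.), MeCN, rt
Reagents that add atoms: N-iodosuccinimide, O=C1CCC(=O)N1I
Why: Electrophilic aromatic iodination, in which the 4-position of the resorcinol diether is para to one benzyloxy group, ortho to the other and less hindered than the 2-position between them.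

Step 13
Reactants: 21 (3R)-4-(benzyloxy)-3-[3,5-bis(benzyloxy)phenyl]-7-bromo-2,3-dihydro-1-benzofuran-2-carboxylic acid (C2 epimer mixture); 23 2,4-bis(benzyloxy)-1-iodobenzene
Product: 25 (2R,3R)-4-(benzyloxy)-2-[2,4-bis(benzyloxy)phenyl]-3-[3,5-bis(benzyloxy)phenyl]-7-bromo-2,3-dihydro-1-benzofuran, via N-(acyloxy)phthalimide ester 24 (not isolated)
Conditions: (a) N-hydroxyphthalimide, DIC, DMAP (cat.), CH2Cl2, rt, evaporate; (b) 23, NiBr2(dme) (10 mol%), 4,4'-di-tert-butyl-2,2'-bipyridine (10 mol%), Zn dust, DMA, rt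
Reagents that add atoms: none
Why: Nickel-catalysed decarboxylative cross-electrophile coupling of a redox-active ester with an aryl iodide, in which zerovalent nickel inserts into the C–I bond of 23 much faster than into the hindered, electron-rich C7'–Br bond and the planar O1'-stabilized C2' radical released from 24 is arylated anti to the C3' aryl group, so both C2' epimers should converge on the 2R,3R-trans ring.

Step 14
Reactants: 12 (3R)-4-(benzyloxy)-3-[3,5-bis(benzyloxy)phenyl]-6-[(E)-2-[4-(benzyloxy)phenyl]ethenyl]-2,3-dihydro-1-benzofuran-2-carboxylic acid (C2 epimer mixture); 25 (2R,3R)-4-(benzyloxy)-2-[2,4-bis(benzyloxy)phenyl]-3-[3,5-bis(benzyloxy)phenyl]-7-bromo-2,3-dihydro-1-benzofuran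
Product: 29 nona-O-benzyl ether of the target, via N-(acyloxy)phthalimide ester 26 (not isolated), via aryllithium 27 (not isolated), via arylzinc chloride 28 (not isolated)
Conditions: (a) 12, N-hydroxyphthalimide, DIC, DMAP (cat.), CH2Cl2, rt, evaporate; (b) 25, t-BuLi (2 equiv), THF, −78 °C, then ZnCl2, −78 °C → rt; (c) combine, NiCl2(dme) (20 mol%), 4,4'-di-tert-butyl-2,2'-bipyridine (40 mol%), THF/DMF, rt, dark
Reagents that add atoms: none
Why: The redox-active ester 26 accepts one electron from low-valent nickel and loses phthalimide anion and CO2 to give the C2 radical of the upper dihydrobenzofuran, which is planar and stabilized by the ring oxygen O1, so both C2 epimers of 12 give the same intermediate; this radical is captured by the aryl–nickel species formed by transmetalation from arylzinc 28, and reductive elimination from trivalent nickel forms the C2–C7' bond. The closest known reaction type is the nickel-catalysed decarboxylative Negishi arylation of redox-active esters of secondary and α-oxygenated carboxylic acids. No ring is closed in this step. The new stereocenter C2 should be controlled by the neighbouring C3 stereocenter: its 3,5-bis(benzyloxy)phenyl group shields one face of the flat radical, and because radical capture by nickel is reversible the aryl group should end up anti to it, giving the (2R,3R)-trans ring. The step needs trans selectivity, a single site on the aryl partner and survival of the E stilbene; the first comes from the C3 substituent, the second from the one C–Br bond at C7' that fixes where zinc sits, and the third from the absence of light and of any sensitizer. The competing path is β-hydride loss toward the aromatic 3-arylbenzofuran, which should be outrun by fast reductive elimination from the aryl(alkyl)nickel intermediate.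

Step 15
Reactants: 29 nona-O-benzyl ether of the target
Product: 30 CNP0217875.2 (target)
Conditions: BCl3, pentamethylbenzene, CH2Cl2, −78 °C; MeOH quench
Reagents that add atoms: none
Why: Lewis acid debenzylation with a cation scavenger, in which BCl3 cleaves the nine aryl benzyl ethers at −78 °C and pentamethylbenzene traps the benzyl cations, conditions that should spare the stilbene and the 2-aryl-2,3-dihydrobenzofuran rings and leave all four stereocenters untouched.

**Compound list**

1 | 4-bromo-2,6-dimethoxybenzaldehyde | COc1cc(Br)cc(OC)c1C=O | starting material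
2 | 4-bromo-2,6-dihydroxybenzaldehyde | O=Cc1c(O)cc(Br)cc1O | intermediate
3 | ethyl 3-(4-bromo-2,6-dihydroxyphenyl)prop-2-enoate (E/Z) | CCOC(=O)C=Cc1c(O)cc(Br)cc1O | intermediate (not isolated)
4 | 7-bromo-5-hydroxy-2H-chromen-2-one | O=c1ccc2c(O)cc(Br)cc2o1 | intermediate
5 | 5-(benzyloxy)-7-bromo-2H-chromen-2-one | O=c1ccc2c(OCc3ccccc3)cc(Br)cc2o1 | intermediate
6 | 1-(benzyloxy)-4-ethenylbenzene | C=Cc1ccc(OCc2ccccc2)cc1 | starting material
7 | 5-(benzyloxy)-7-[(E)-2-[4-(benzyloxy)phenyl]ethenyl]-2H-chromen-2-one | O=c1ccc2c(OCc3ccccc3)cc(/C=C/c3ccc(OCc4ccccc4)cc3)cc2o1 | intermediate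
8 | [3,5-bis(benzyloxy)phenyl]boronic acid | OB(O)c1cc(OCc2ccccc2)cc(OCc2ccccc2)c1 | starting material
9 | (4R)-5-(benzyloxy)-4-[3,5-bis(benzyloxy)phenyl]-7-[(E)-2-[4-(benzyloxy)phenyl]ethenyl]-3,4-dihydro-2H-chromen-2-one | c1ccccc1COc1ccc(/C=C/c2cc(OCc4ccccc4)c3c(c2)OC(=O)C[C@@H]3c2cc(OCc4ccccc4)cc(OCc4ccccc4)c2)cc1 | intermediate
10 | (4R)-5-(benzyloxy)-4-[3,5-bis(benzyloxy)phenyl]-7-[(E)-2-[4-(benzyloxy)phenyl]ethenyl]-3-bromo-3,4-dihydro-2H-chromen-2-one (C3 epimers) | c1ccccc1COc1ccc(/C=C/c2cc(OCc4ccccc4)c3c(c2)OC(=O)C(Br)[C@@H]3c2cc(OCc4ccccc4)cc(OCc4ccccc4)c2)cc1 | intermediate (not isolated)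
11 | (3R)-3-[2-(benzyloxy)-4-[(E)-2-[4-(benzyloxy)phenyl]ethenyl]-6-hydroxyphenyl]-3-[3,5-bis(benzyloxy)phenyl]-2-bromopropanoic acid (C2 epimers, present as its dilithium salt) | c1ccccc1COc1ccc(/C=C/c2cc(OCc4ccccc4)c([C@H](C(Br)C(=O)O)c3cc(OCc4ccccc4)cc(OCc4ccccc4)c3)c(O)c2)cc1 | intermediate (not isolated)
12 | (3R)-4-(benzyloxy)-3-[3,5-bis(benzyloxy)phenyl]-6-[(E)-2-[4-(benzyloxy)phenyl]ethenyl]-2,3-dihydro-1-benzofuran-2-carboxylic acid (C2 epimer mixture) | c1ccccc1COc1ccc(/C=C/c2cc(OCc4ccccc4)c3c(c2)OC(C(=O)O)[C@@H]3c2cc(OCc4ccccc4)cc(OCc4ccccc4)c2)cc1 | intermediate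
13 | 3-(benzyloxy)phenol | Oc1cccc(OCc2ccccc2)c1 | starting material
14 | 5-(benzyloxy)-2-bromophenol | Oc1cc(OCc2ccccc2)ccc1Br | intermediate
15 | 6-(benzyloxy)-3-bromo-2-hydroxybenzaldehyde | O=Cc1c(O)c(Br)ccc1OCc1ccccc1 | intermediate
16 | ethyl 3-[6-(benzyloxy)-3-bromo-2-hydroxyphenyl]prop-2-enoate (E/Z) | CCOC(=O)C=Cc1c(O)c(Br)ccc1OCc1ccccc1 | intermediate (not isolated)
17 | 5-(benzyloxy)-8-bromo-2H-chromen-2-one | O=c1ccc2c(OCc3ccccc3)ccc(Br)c2o1 | intermediate
18 | (4R)-5-(benzyloxy)-4-[3,5-bis(benzyloxy)phenyl]-8-bromo-3,4-dihydro-2H-chromen-2-one | Brc1ccc(OCc2ccccc2)c2c1OC(=O)C[C@@H]2c1cc(OCc2ccccc2)cc(OCc2ccccc2)c1 | intermediate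
19 | (4R)-5-(benzyloxy)-4-[3,5-bis(benzyloxy)phenyl]-3,8-dibromo-3,4-dihydro-2H-chromen-2-one (C3 epimers) | Brc1ccc(OCc2ccccc2)c2c1OC(=O)C(Br)[C@@H]2c1cc(OCc2ccccc2)cc(OCc2ccccc2)c1 | intermediate (not isolated)
20 | (3R)-3-[6-(benzyloxy)-3-bromo-2-hydroxyphenyl]-3-[3,5-bis(benzyloxy)phenyl]-2-bromopropanoic acid (C2 epimers, present as its dilithium salt) | Brc1ccc(OCc2ccccc2)c([C@H](C(Br)C(=O)O)c2cc(OCc3ccccc3)cc(OCc3ccccc3)c2)c1O | intermediate (not isolated)
21 | (3R)-4-(benzyloxy)-3-[3,5-bis(benzyloxy)phenyl]-7-bromo-2,3-dihydro-1-benzofuran-2-carboxylic acid (C2 epimer mixture) | Brc1ccc(OCc2ccccc2)c2c1OC(C(=O)O)[C@@H]2c1cc(OCc2ccccc2)cc(OCc2ccccc2)c1 | intermediate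
22 | 1,3-bis(benzyloxy)benzene | c1ccc(COc2cccc(OCc3ccccc3)c2)cc1 | starting material
23 | 2,4-bis(benzyloxy)-1-iodobenzene | Ic1ccc(OCc2ccccc2)cc1OCc1ccccc1 | intermediate
24 | 1,3-dioxoisoindolin-2-yl (3R)-4-(benzyloxy)-3-[3,5-bis(benzyloxy)phenyl]-7-bromo-2,3-dihydro-1-benzofuran-2-carboxylate (C2 epimers) | Brc1ccc(OCc2ccccc2)c2c1OC(C(=O)ON1C(=O)c3ccccc3C1=O)[C@@H]2c1cc(OCc2ccccc2)cc(OCc2ccccc2)c1 | intermediate (not isolated)
25 | (2R,3R)-4-(benzyloxy)-2-[2,4-bis(benzyloxy)phenyl]-3-[3,5-bis(benzyloxy)phenyl]-7-bromo-2,3-dihydro-1-benzofuran | Brc1ccc(OCc2ccccc2)c2c1O[C@@H](c1ccc(OCc3ccccc3)cc1OCc1ccccc1)[C@@H]2c1cc(OCc2ccccc2)cc(OCc2ccccc2)c1 | intermediate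
26 | 1,3-dioxoisoindolin-2-yl (3R)-4-(benzyloxy)-3-[3,5-bis(benzyloxy)phenyl]-6-[(E)-2-[4-(benzyloxy)phenyl]ethenyl]-2,3-dihydro-1-benzofuran-2-carboxylate (C2 epimers) | c1ccccc1COc1ccc(/C=C/c2cc(OCc4ccccc4)c3c(c2)OC(C(=O)ON2C(=O)c4ccccc4C2=O)[C@@H]3c2cc(OCc4ccccc4)cc(OCc4ccccc4)c2)cc1 | intermediate (not isolated)
27 | [(2R,3R)-4-(benzyloxy)-2-[2,4-bis(benzyloxy)phenyl]-3-[3,5-bis(benzyloxy)phenyl]-2,3-dihydro-1-benzofuran-7-yl]lithium | [Li]c1ccc(OCc2ccccc2)c2c1O[C@@H](c1ccc(OCc3ccccc3)cc1OCc1ccccc1)[C@@H]2c1cc(OCc2ccccc2)cc(OCc2ccccc2)c1 | intermediate (not isolated)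
28 | [(2R,3R)-4-(benzyloxy)-2-[2,4-bis(benzyloxy)phenyl]-3-[3,5-bis(benzyloxy)phenyl]-2,3-dihydro-1-benzofuran-7-yl]zinc chloride | Cl[Zn]c1ccc(OCc2ccccc2)c2c1O[C@@H](c1ccc(OCc3ccccc3)cc1OCc1ccccc1)[C@@H]2c1cc(OCc2ccccc2)cc(OCc2ccccc2)c1 | intermediate (not isolated)
29 | (2R,3R)-4-(benzyloxy)-2-[(2R,3R)-4-(benzyloxy)-2-[2,4-bis(benzyloxy)phenyl]-3-[3,5-bis(benzyloxy)phenyl]-2,3-dihydro-1-benzofuran-7-yl]-3-[3,5-bis(benzyloxy)phenyl]-6-[(E)-2-[4-(benzyloxy)phenyl]ethenyl]-2,3-dihydro-1-benzofuran (nona-O-benzyl ether of the target) | c1ccccc1COc1ccc(/C=C/c2cc(OCc5ccccc5)c3c(c2)O[C@@H](c2ccc(OCc5ccccc5)c4c2O[C@@H](c2ccc(OCc5ccccc5)cc2OCc5ccccc5)[C@@H]4c2cc(OCc5ccccc5)cc(OCc5ccccc5)c2)[C@@H]3c2cc(OCc5ccccc5)cc(OCc5ccccc5)c2)cc1 | intermediate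
30 | 4-[(2R,3R)-3-(3,5-dihydroxyphenyl)-7-[(2R,3R)-3-(3,5-dihydroxyphenyl)-4-hydroxy-6-[(E)-2-(4-hydroxyphenyl)ethenyl]-2,3-dihydro-1-benzofuran-2-yl]-4-hydroxy-2,3-dihydro-1-benzofuran-2-yl]benzene-1,3-diol (CNP0217875.2) | Oc1ccc(/C=C/c2cc(O)c3c(c2)O[C@@H](c2ccc(O)c4c2O[C@@H](c2ccc(O)cc2O)[C@@H]4c2cc(O)cc(O)c2)[C@@H]3c2cc(O)cc(O)c2)cc1 | target

**Step count and risks**

Total step count: 15. Longest linear sequence: 8 steps (steps 1–6, 14, 15; the sequence 7–11, 13, 14, 15 is equally long).

Steps most likely to fail: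

1. Step 14. Transmetalation from the bulky, electron-rich arylzinc may be slow, so that the redox-active ester is used up by simple reduction or by β-hydride elimination toward aromatization of the furan ring; the facial bias at C2 may also be too small. The fallback replaces the radical coupling by a polar one; it sets out from 12 and 25 and comes back at 29. Oxidative decarboxylation of 12 with Pb(OAc)4 (Cu(OAc)2 cat., pyridine, benzene) would give (3R)-4-(benzyloxy)-3-[3,5-bis(benzyloxy)phenyl]-6-[(E)-2-[4-(benzyloxy)phenyl]ethenyl]-2,3-dihydro-1-benzofuran-2-yl acetate F1. Bromine–lithium exchange on 25 (t-BuLi), B(OMe)3 and aqueous KHF2 would give potassium [(2R,3R)-4-(benzyloxy)-2-[2,4-bis(benzyloxy)phenyl]-3-[3,5-bis(benzyloxy)phenyl]-2,3-dihydro-1-benzofuran-7-yl]trifluoroborate F2. BF3·OEt2 in CH2Cl2/MeCN at low temperature should ionize F1 to the O1-stabilized oxocarbenium ion, which takes the aryl group from boron at the ipso carbon and anti to the C3 aryl group to give 29.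

2. Step 13. Nickel may also insert into the C7'–Br bond of the ester (oligomerization), or oxidative addition to the ortho-benzyloxy iodide may be slower than reductive decay of the ester. The fallback forms the C2'–aryl bond without nickel; it sets out from 21 and 22 and comes back at 25. Oxidative decarboxylation of 21 with Pb(OAc)4 would give (3R)-4-(benzyloxy)-3-[3,5-bis(benzyloxy)phenyl]-7-bromo-2,3-dihydro-1-benzofuran-2-yl acetate F3. BF3·OEt2 in CH2Cl2 at −78 °C with 22 in excess should then give a Friedel–Crafts arylation of the oxocarbenium ion through the 4-position of the resorcinol diether and anti to the C3' aryl group, leading to 25 with the aryl bromide untouched.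

3. Step 5 (and its twin, step 10). Aryl transfer from rhodium next to the peri 5-benzyloxy group may be slow, so that protodeboronation wins and the enantioselectivity erodes. The fallback sets the stereocenter by hydride delivery instead of aryl delivery; it sets out from 7 and 8 and comes back at 9. An oxidative Heck arylation (Pd(OAc)2, 1,10-phenanthroline, O2, DMF) would give 5-(benzyloxy)-4-[3,5-bis(benzyloxy)phenyl]-7-[(E)-2-[4-(benzyloxy)phenyl]ethenyl]-2H-chromen-2-one F4. Asymmetric conjugate reduction of F4 with a copper hydride catalyst (Cu(OAc)2, DTBM-SEGPHOS of the antipode that gives 4R, HSiMe(OEt)2, t-BuOH, toluene) should give 9, the small hydride being little affected by the peri substituent. For step 10 the same two operations would lead from 17 and 8 through 5-(benzyloxy)-4-[3,5-bis(benzyloxy)phenyl]-8-bromo-2H-chromen-2-one F5 to 18.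

Further compounds
F1 | step 14 | (3R)-4-(benzyloxy)-3-[3,5-bis(benzyloxy)phenyl]-6-[(E)-2-[4-(benzyloxy)phenyl]ethenyl]-2,3-dihydro-1-benzofuran-2-yl acetate (C2 epimers) | c1ccccc1COc1ccc(/C=C/c2cc(OCc4ccccc4)c3c(c2)OC(OC(C)=O)[C@@H]3c2cc(OCc4ccccc4)cc(OCc4ccccc4)c2)cc1
F2 | step 14 | potassium [(2R,3R)-4-(benzyloxy)-2-[2,4-bis(benzyloxy)phenyl]-3-[3,5-bis(benzyloxy)phenyl]-2,3-dihydro-1-benzofuran-7-yl]trifluoroborate | [K+].F[B-](F)(F)c1ccc(OCc2ccccc2)c2c1O[C@@H](c1ccc(OCc3ccccc3)cc1OCc1ccccc1)[C@@H]2c1cc(OCc2ccccc2)cc(OCc2ccccc2)c1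
F3 | step 13 | (3R)-4-(benzyloxy)-3-[3,5-bis(benzyloxy)phenyl]-7-bromo-2,3-dihydro-1-benzofuran-2-yl acetate (C2 epimers) | Brc1ccc(OCc2ccccc2)c2c1OC(OC(C)=O)[C@@H]2c1cc(OCc2ccccc2)cc(OCc2ccccc2)c1
F4 | step 5 | 5-(benzyloxy)-4-[3,5-bis(benzyloxy)phenyl]-7-[(E)-2-[4-(benzyloxy)phenyl]ethenyl]-2H-chromen-2-one | O=c1cc(-c2cc(OCc3ccccc3)cc(OCc3ccccc3)c2)c2c(OCc3ccccc3)cc(/C=C/c3ccc(OCc4ccccc4)cc3)cc2o1
F5 | step 10 | 5-(benzyloxy)-4-[3,5-bis(benzyloxy)phenyl]-8-bromo-2H-chromen-2-one | O=c1cc(-c2cc(OCc3ccccc3)cc(OCc3ccccc3)c2)c2c(OCc3ccccc3)ccc(Br)c2o1
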